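A direct plan would buy ring A as methyl 3,5-dihydroxybenzoate A1, turn it by formylation, monosilylation and Mitsunobu methylation into aldehyde A2, and add the lithiated silyl ynol ether A3, (ethynyloxy)triisopropylsilane, to A2 with lactonisation to the phthalide ynol ether A4.
Ring B would then be grown on the alkyne of A4 by thermal benzannulation with the cyclobutenone A5, 3-methylcyclobut-2-en-1-one, to give the 3-arylphthalide A6; DDQ oxidation of A6 to keto acid A7, re-esterification, acetylation and desilylation would finish.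
Weakest point, the making and use of the two-carbon ynol ether: A3 would have to be set free with carbonate in methanol and then lithiated, although silyl ynol ethers are solvolysed through ketenes, and A4 carries a propargylic acyloxy leaving group on an electron-rich alkyne that would have to survive 80–110 °C while A5 opens to its vinylketene.
Second, the lactone detour: the benzophenone carbon would be carried as a carbinol in A4 and A6, so the methyl ester is consumed and rebuilt, and the late DDQ oxidation of A6 to A7 beside a free electron-rich phenol (quinone methide formation, overoxidation) adds risk but no skeleton.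
Third, the opening on A1: formylation between the two hydroxyls (C4) would compete with C2, and three steps of selective silylation and methylation would be spent only to tell two ring A oxygens apart.

**Retrosynthetic overview**
Ring A of the target (C1 CO2Me, C2 aroyl, C3 OMe, C4 H, C5 OH, C6 H) carries exactly the pattern that a 1,1-dimethoxy-3-silyloxybuta-1,3-diene lays down on an acetylenic keto ester, so ring A is cut at C1–C6 and C2–C3.
This leads to diene 17 (three steps from acetyl chloride) and ynone 10, in which the benzophenone carbonyl and the methyl ester already stand at their final oxidation level; 10 comes from orcinol (ring B, bought) by lithiation between the two oxygens, formylation, propiolate addition and oxidation.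
Ring order: ring B is bought, ring A is formed last by Diels–Alder reaction and loss of methanol, which places OMe, the silyl ether, the ester and the ketone in one operation.
No ynol ether, no lactone and no late oxidation occur; ring A leaves the key step as a silyl ether, so that after hydrogenolysis only the two equivalent, chelated ring B hydroxyls are free for monoacetylation.

Key step: step 8

Remark: the target has no stereocentre; carbinol 9 is formed as a racemate and its centre is removed by the oxidation in step 4.

Step 1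
Reactants: 1 orcinol (5-methylbenzene-1,3-diol)
Product: 2 1,3-bis(benzyloxy)-5-methylbenzene
Conditions: BnBr (2.2 equiv), K2CO3, DMF, 60 °C
Reagents that add atoms: benzyl bromide BrCc1ccccc1
Why: Williamson ether synthesis on both phenoxides, the benzyl ethers serving later as directing groups for lithiation and being removable by hydrogenolysis without harm to a silyl ether, an ester or an aryl ketone.

Step 2
Reactants: 2 1,3-bis(benzyloxy)-5-methylbenzene
Product: 5 2,6-bis(benzyloxy)-4-methylbenzaldehyde, via aryllithium 3 (not isolated), via lithium hemiaminolate 4 (not isolated)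
Conditions: n-BuLi (1.1 equiv), THF, 0 °C; DMF, 0 °C → rt; 1 M HCl, 0 °C
Reagents that add atoms: N,N-dimethylformamide CN(C)C=O
Why: Directed ortho-metalation at C2, the ring position flanked by two coordinating oxygens and therefore the most acidic, followed by Bouveault-type formylation of the aryllithium with DMF and collapse of the hemiaminolate on acidic work-up.

Step 3
Reactants: 5 2,6-bis(benzyloxy)-4-methylbenzaldehyde; 6 methyl propiolate
Product: 9 rac-methyl 4-[2,6-bis(benzyloxy)-4-methylphenyl]-4-hydroxybut-2-ynoate, via lithiated methyl propiolate 7 (not isolated), via lithium alkoxide 8 (not isolated)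
Conditions: 6 (1.3 equiv), LiN(SiMe3)2 (1.25 equiv), THF, −78 °C; then 5, −78 °C; AcOH, −78 °C
Reagents that add atoms: none
Why: 1,2-Addition of a lithium acetylide to the aldehyde, the propiolate anion being kept at −78 °C to prevent self-condensation, with the new carbinol centre formed as a racemate because it is oxidised in the next step.

Step 4
Reactants: 9 rac-methyl 4-[2,6-bis(benzyloxy)-4-methylphenyl]-4-hydroxybut-2-ynoate
Product: 10 methyl 4-[2,6-bis(benzyloxy)-4-methylphenyl]-4-oxobut-2-ynoate
Conditions: activated MnO2 (excess), CH2Cl2, rt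
Reagents that add atoms: none
Why: MnO2 oxidation of an alcohol that is both benzylic and propargylic, under neutral heterogeneous conditions that should spare the Michael-acceptor ynoate.

Step 5
Reactants: 11 acetyl chloride; 12 1,1-dichloroethene
Product: 14 4,4-dichlorobut-3-en-2-one, via trichloro ketone 13 (not isolated)
Conditions: AlCl3, CH2Cl2, 0 °C → rt; ice, aq HCl; distillation (loss of HCl)
Reagents that add atoms: none
Why: Friedel–Crafts-type acylation of the alkene by the acylium ion with chloride capture, followed by loss of HCl on distillation to the conjugated dichlorovinyl ketone.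

Step 6
Reactants: 14 4,4-dichlorobut-3-en-2-one
Product: 16 4,4-dimethoxybut-3-en-2-one, via chloro methoxy enone 15 (not isolated)
Conditions: NaOMe (2.1 equiv), MeOH, 0 °C → rt
Reagents that add atoms: sodium methoxide [Na+].[O-]C
Why: Twofold nucleophilic vinylic substitution (addition–elimination) of methoxide at the β-carbon of the β,β-dichloro enone, which gives the acyl ketene acetal.

Step 7
Reactants: 16 4,4-dimethoxybut-3-en-2-one
Product: 17 3-[(tert-butyldimethylsilyl)oxy]-1,1-dimethoxybuta-1,3-diene
Conditions: TBSOTf (1.1 equiv), Et3N (1.5 equiv), Et2O, 0 °C; filtration, bulb-to-bulb distillation, stored cold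
Reagents that add atoms: tert-butyldimethylsilyl trifluoromethanesulfonate CC(C)(C)[Si](C)(C)OS(=O)(=O)C(F)(F)F
Why: Soft enolisation and O-silylation of the methyl ketone on its only enolisable side, the amine keeping the medium basic so that the acid-sensitive ketene acetal survives.

Step 8
Reactants: 10 methyl 4-[2,6-bis(benzyloxy)-4-methylphenyl]-4-oxobut-2-ynoate; 17 3-[(tert-butyldimethylsilyl)oxy]-1,1-dimethoxybuta-1,3-diene
Product: 19 methyl 2-[2,6-bis(benzyloxy)-4-methylbenzoyl]-5-[(tert-butyldimethylsilyl)oxy]-3-methoxybenzoate, via cyclohexadiene ketal 18 (not isolated)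
Conditions: 17 (1.5 equiv), PhMe, 0 °C → rt; then 80 °C
Reagents that add atoms: none
Why: Normal-electron-demand Diels–Alder reaction of the electron-poor acetylenic keto ester 10 with the electron-rich ketene acetal diene 17, probably asynchronous with the first bond formed in a Michael sense, should give the cyclohexa-1,4-diene ketal 18, which aromatises by 1,4-elimination of methanol (C3–OMe and C6–H) while the silyl enol ether is carried through as the aryl silyl ether. The closest known reaction type is the benzannulation of 1,1-dialkoxy-3-silyloxybutadienes and 1-methoxy-3-silyloxybutadienes with acetylenic esters and ketones, which gives 3-methoxy-5-hydroxy benzoates and phthalates. Ring A is the only ring closed, by an intermolecular [4+2] cycloaddition that forms C1–C6 and C2–C3 and leaves both carbonyl groups untouched. No stereocentre is formed, since the sp3 centres of 18 are lost on aromatisation. The step needs regiocontrol: the unsubstituted CH2 terminus of 17 (largest HOMO coefficient) must bond to the alkyne carbon β to the ketone, that is the carbon bearing CO2Me, which the stronger acceptor (the aryl ketone, twisted out of conjugation with ring B by its two ortho benzyloxy groups) should secure, so that C(OMe)2 ends next to the aroyl carbon and the silyloxy carbon para to it. It also needs chemoselectivity for the alkyne over the ketone carbonyl, which the same two ortho substituents shield from Mukaiyama-type addition.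

Step 9
Reactants: 19 methyl 2-[2,6-bis(benzyloxy)-4-methylbenzoyl]-5-[(tert-butyldimethylsilyl)oxy]-3-methoxybenzoate
Product: 20 methyl 5-[(tert-butyldimethylsilyl)oxy]-2-(2,6-dihydroxy-4-methylbenzoyl)-3-methoxybenzoate
Conditions: H2 (1 atm), Pd/C (10 wt %), EtOAc, rt
Reagents that add atoms: none
Why: Hydrogenolysis of both aryl benzyl ethers over palladium on carbon, under which the hindered, electron-rich diaryl ketone, the aryl silyl ether and the methyl ester should stay intact.

Step 10
Reactants: 20 methyl 5-[(tert-butyldimethylsilyl)oxy]-2-(2,6-dihydroxy-4-methylbenzoyl)-3-methoxybenzoate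
Product: 21 methyl 2-(2-acetoxy-6-hydroxy-4-methylbenzoyl)-5-[(tert-butyldimethylsilyl)oxy]-3-methoxybenzoate
Conditions: Ac2O (1.05 equiv), pyridine, DMAP (5 mol %), CH2Cl2, 0 °C
Reagents that add atoms: acetic anhydride CC(=O)OC(C)=O
Why: Phenol acylation in which the two ring B hydroxyls are equivalent (symmetry about the C1'–C4' axis), and after the first acetylation the remaining hydroxyl is locked in a strong hydrogen bond to the ketone and shielded, so that one equivalent of anhydride should stop at the monoacetate.

Step 11
Reactants: 21 methyl 2-(2-acetoxy-6-hydroxy-4-methylbenzoyl)-5-[(tert-butyldimethylsilyl)oxy]-3-methoxybenzoate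
Product: 22 penibenzophenone C, methyl 2-(2-acetoxy-6-hydroxy-4-methylbenzoyl)-5-hydroxy-3-methoxybenzoate
Conditions: Bu4NF, AcOH (1:1), THF, 0 °C
Reagents that add atoms: none
Why: Fluoride cleavage of the aryl silyl ether under acetic acid buffering, so that the liberated ring A phenoxide is protonated at once and the aryl acetate is neither cleaved nor transferred.

**Compound list**
1 | orcinol (5-methylbenzene-1,3-diol) | Cc1cc(O)cc(O)c1 | starting material
2 | 1,3-bis(benzyloxy)-5-methylbenzene | Cc1cc(OCc2ccccc2)cc(OCc2ccccc2)c1 | intermediate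
3 | [2,6-bis(benzyloxy)-4-methylphenyl]lithium | [Li]c1c(OCc2ccccc2)cc(C)cc1OCc1ccccc1 | intermediate (not isolated)
4 | lithium [2,6-bis(benzyloxy)-4-methylphenyl](dimethylamino)methanolate (racemic) | [Li+].[O-]C(N(C)C)c1c(OCc2ccccc2)cc(C)cc1OCc1ccccc1 | intermediate (not isolated)
5 | 2,6-bis(benzyloxy)-4-methylbenzaldehyde | O=Cc1c(OCc2ccccc2)cc(C)cc1OCc1ccccc1 | intermediate
6 | methyl propiolate | C#CC(=O)OC | starting material
7 | lithium 3-methoxy-3-oxoprop-1-yn-1-ide (lithiated methyl propiolate) | [Li]C#CC(=O)OC | intermediate (not isolated)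
8 | lithium alkoxide of methyl 4-[2,6-bis(benzyloxy)-4-methylphenyl]-4-hydroxybut-2-ynoate (racemic) | [Li+].[O-]C(C#CC(=O)OC)c1c(OCc2ccccc2)cc(C)cc1OCc1ccccc1 | intermediate (not isolated)
9 | rac-methyl 4-[2,6-bis(benzyloxy)-4-methylphenyl]-4-hydroxybut-2-ynoate | COC(=O)C#CC(O)c1c(OCc2ccccc2)cc(C)cc1OCc1ccccc1 | intermediate
10 | methyl 4-[2,6-bis(benzyloxy)-4-methylphenyl]-4-oxobut-2-ynoate | COC(=O)C#CC(=O)c1c(OCc2ccccc2)cc(C)cc1OCc1ccccc1 | intermediate (precursor of the key step)
11 | acetyl chloride | CC(=O)Cl | starting material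
12 | 1,1-dichloroethene | C=C(Cl)Cl | starting material
13 | 4,4,4-trichlorobutan-2-one | CC(=O)CC(Cl)(Cl)Cl | intermediate (not isolated)
14 | 4,4-dichlorobut-3-en-2-one | CC(=O)C=C(Cl)Cl | intermediate
15 | 4-chloro-4-methoxybut-3-en-2-one (mixture of double bond isomers) | CC(=O)C=C(Cl)OC | intermediate (not isolated)
16 | 4,4-dimethoxybut-3-en-2-one | CC(=O)C=C(OC)OC | intermediate
17 | 3-[(tert-butyldimethylsilyl)oxy]-1,1-dimethoxybuta-1,3-diene | C=C(O[Si](C)(C)C(C)(C)C)C=C(OC)OC | intermediate (precursor of the key step)
18 | methyl 2-[2,6-bis(benzyloxy)-4-methylbenzoyl]-5-[(tert-butyldimethylsilyl)oxy]-3,3-dimethoxycyclohexa-1,4-diene-1-carboxylate | COC(=O)C1=C(C(=O)c2c(OCc3ccccc3)cc(C)cc2OCc2ccccc2)C(OC)(OC)C=C(O[Si](C)(C)C(C)(C)C)C1 | intermediate (not isolated)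
19 | methyl 2-[2,6-bis(benzyloxy)-4-methylbenzoyl]-5-[(tert-butyldimethylsilyl)oxy]-3-methoxybenzoate | COC(=O)c1cc(O[Si](C)(C)C(C)(C)C)cc(OC)c1C(=O)c1c(OCc2ccccc2)cc(C)cc1OCc1ccccc1 | intermediate (product of the key step)
20 | methyl 5-[(tert-butyldimethylsilyl)oxy]-2-(2,6-dihydroxy-4-methylbenzoyl)-3-methoxybenzoate | COC(=O)c1cc(O[Si](C)(C)C(C)(C)C)cc(OC)c1C(=O)c1c(O)cc(C)cc1O | intermediate
21 | methyl 2-(2-acetoxy-6-hydroxy-4-methylbenzoyl)-5-[(tert-butyldimethylsilyl)oxy]-3-methoxybenzoate | COC(=O)c1cc(O[Si](C)(C)C(C)(C)C)cc(OC)c1C(=O)c1c(O)cc(C)cc1OC(C)=O | intermediate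
22 | penibenzophenone C, methyl 2-(2-acetoxy-6-hydroxy-4-methylbenzoyl)-5-hydroxy-3-methoxybenzoate | COC(=O)c1cc(O)cc(OC)c1C(=O)c1c(O)cc(C)cc1OC(C)=O | target

**Step count and risks**
Total step count: 11. Longest linear sequence: 8 steps (steps 1–4 and 8–11); the diene branch (steps 5–7) has 3 steps.

Steps most likely to fail:

Step 8. Ring closure at the hindered ketene acetal carbon may fall behind the first bond formation, so that the reaction stops at an open-chain Michael adduct or the diene is lost by desilylation. Partial loss of the silyl group during aromatisation is also possible and would be repaired by resilylation. Fallback, setting out from carbinol 9: amine-catalysed redox isomerisation (DABCO, DMSO, rt) should give methyl (2E)-4-[2,6-bis(benzyloxy)-4-methylphenyl]-4-oxobut-2-enoate F1, an alkene dienophile of a well-tried kind with the same ketone-controlled orientation. Its Diels–Alder reaction with 17 (PhMe, rt to 60 °C) would give rac-trans-methyl 2-[2,6-bis(benzyloxy)-4-methylbenzoyl]-5-[(tert-butyldimethylsilyl)oxy]-3,3-dimethoxycyclohex-4-ene-1-carboxylate F2. DBU would then remove methanol to give rac-methyl 2-[2,6-bis(benzyloxy)-4-methylbenzoyl]-5-[(tert-butyldimethylsilyl)oxy]-3-methoxycyclohexa-2,4-diene-1-carboxylate F3, and dehydrogenation with DDQ would come back to the route at 19.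

Step 10. Acetylation may run on to the diacetate or stop short, leaving a mixture of diol, monoacetate and diacetate that is hard to separate. Fallback, setting out from 19: chelation-controlled cleavage of one benzyl ether (BCl3, 1.1 equiv, CH2Cl2, −78 °C) would give methyl 2-[2-(benzyloxy)-6-hydroxy-4-methylbenzoyl]-5-[(tert-butyldimethylsilyl)oxy]-3-methoxybenzoate F4. Its single free phenol would be acetylated (Ac2O, pyridine, DMAP) to methyl 2-[2-acetoxy-6-(benzyloxy)-4-methylbenzoyl]-5-[(tert-butyldimethylsilyl)oxy]-3-methoxybenzoate F5. Hydrogenolysis (H2, Pd/C) of the remaining benzyl ether would come back to the route at 21.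

Step 2. Lithiation at a benzylic CH2 with subsequent [1,2]-Wittig rearrangement may compete with ring lithiation. Fallback, setting out from 1: the ether without benzylic hydrogen, 1,3-bis(methoxymethoxy)-5-methylbenzene F6 (MOMCl, i-Pr2NEt, CH2Cl2), would be lithiated and formylated (n-BuLi, THF, 0 °C; DMF) to 2,6-bis(methoxymethoxy)-4-methylbenzaldehyde F7. Deprotection (HCl, MeOH) would give 2,6-dihydroxy-4-methylbenzaldehyde F8, and benzylation (BnBr, K2CO3, DMF) would come back to the route at 5.

**Further compounds**
F1 | step 8 | methyl (2E)-4-[2,6-bis(benzyloxy)-4-methylphenyl]-4-oxobut-2-enoate | COC(=O)/C=C/C(=O)c1c(OCc2ccccc2)cc(C)cc1OCc1ccccc1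
F2 | step 8 | rac-trans-methyl 2-[2,6-bis(benzyloxy)-4-methylbenzoyl]-5-[(tert-butyldimethylsilyl)oxy]-3,3-dimethoxycyclohex-4-ene-1-carboxylate (one enantiomer drawn) | COC(=O)[C@@H]1CC(O[Si](C)(C)C(C)(C)C)=CC(OC)(OC)[C@H]1C(=O)c1c(OCc2ccccc2)cc(C)cc1OCc1ccccc1
F3 | step 8 | rac-methyl 2-[2,6-bis(benzyloxy)-4-methylbenzoyl]-5-[(tert-butyldimethylsilyl)oxy]-3-methoxycyclohexa-2,4-diene-1-carboxylate | COC(=O)C1CC(O[Si](C)(C)C(C)(C)C)=CC(OC)=C1C(=O)c1c(OCc2ccccc2)cc(C)cc1OCc1ccccc1
F4 | step 10 | methyl 2-[2-(benzyloxy)-6-hydroxy-4-methylbenzoyl]-5-[(tert-butyldimethylsilyl)oxy]-3-methoxybenzoate | COC(=O)c1cc(O[Si](C)(C)C(C)(C)C)cc(OC)c1C(=O)c1c(O)cc(C)cc1OCc1ccccc1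
F5 | step 10 | methyl 2-[2-acetoxy-6-(benzyloxy)-4-methylbenzoyl]-5-[(tert-butyldimethylsilyl)oxy]-3-methoxybenzoate | COC(=O)c1cc(O[Si](C)(C)C(C)(C)C)cc(OC)c1C(=O)c1c(OC(C)=O)cc(C)cc1OCc1ccccc1
F6 | step 2 | 1,3-bis(methoxymethoxy)-5-methylbenzene | Cc1cc(OCOC)cc(OCOC)c1
F7 | step 2 | 2,6-bis(methoxymethoxy)-4-methylbenzaldehyde | O=Cc1c(OCOC)cc(C)cc1OCOC
F8 | step 2 | 2,6-dihydroxy-4-methylbenzaldehyde | O=Cc1c(O)cc(C)cc1O
A1 | direct plan | methyl 3,5-dihydroxybenzoate | COC(=O)c1cc(O)cc(O)c1
A2 | direct plan | methyl 2-formyl-3-methoxy-5-[(triisopropylsilyl)oxy]benzoate | COC(=O)c1cc(O[Si](C(C)C)(C(C)C)C(C)C)cc(OC)c1C=O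
A3 | direct plan | (ethynyloxy)triisopropylsilane | C#CO[Si](C(C)C)(C(C)C)C(C)C
A4 | direct plan | rac-4-methoxy-6-[(triisopropylsilyl)oxy]-3-{[(triisopropylsilyl)oxy]ethynyl}-2-benzofuran-1(3H)-one | O=C1OC(C#CO[Si](C(C)C)(C(C)C)C(C)C)c2c(OC)cc(O[Si](C(C)C)(C(C)C)C(C)C)cc12
A5 | direct plan | 3-methylcyclobut-2-en-1-one | CC1=CC(=O)C1
A6 | direct plan | rac-3-{2-hydroxy-4-methyl-6-[(triisopropylsilyl)oxy]phenyl}-4-methoxy-6-[(triisopropylsilyl)oxy]-2-benzofuran-1(3H)-one | O=C1OC(c2c(O)cc(C)cc2O[Si](C(C)C)(C(C)C)C(C)C)c2c(OC)cc(O[Si](C(C)C)(C(C)C)C(C)C)cc12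
A7 | direct plan | 2-{2-hydroxy-4-methyl-6-[(triisopropylsilyl)oxy]benzoyl}-3-methoxy-5-[(triisopropylsilyl)oxy]benzoic acid | OC(=O)c1cc(O[Si](C(C)C)(C(C)C)C(C)C)cc(OC)c1C(=O)c1c(O)cc(C)cc1O[Si](C(C)C)(C(C)C)C(C)C
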